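## Plan

1. **Cuts.** The three MOM ethers come off last. Ring C is opened at C4–C4a (the ring-closing bond) and at O1–C8a, giving the C4a≡C8a aryne 18 and the alkoxide of β-hydroxy amide 16. C8–geranyl and C4a–Si go back through two ortho-metalations to phloroglucinol. C2–C3 goes back through a crossed Claisen condensation to methyl 4-hydroxybenzoate and N,N-dimethylacetamide.
2. **Enabling feature.** O1 and the carbonyl C4 of ring C sit on the adjacent ring-A carbons C8a and C4a. C4a is flanked by the C5 oxygen and C8a by the C8 geranyl group. The C5 oxygen therefore polarises a C4a≡C8a aryne so that it takes oxygen at C8a and leaves its carbanion on C4a, at six-ring distance from C4.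
3. **Order.** Rings A and B are bought. A carbamate on the oxygen of the future C8a steers SiMe3 to C4a and geranyl to C8 and leaves C6–H alone, which settles 8- versus 6-geranyl. Ring C then arises in one operation in the penultimate step.
4. **Stereochemistry.** C2 (S) is set by Noyori–Ikariya transfer hydrogenation of keto amide 15. No bond at C2 is touched afterwards, and the ketone appears only at the acidic quench. The 2''E alkene comes with geranyl bromide.
5. **Helpers.** The carbamate is removed in step 5. SiMe3 and OTf leave in the key step, NMe2 leaves at its quench, and MOM is removed in step 11.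

Key step: step 10

Remark: flavanone numbering (O1, C2, C3, C4, C4a, C5–C8, C8a) is used for the ring positions of all intermediates, and compounds 1, 6, 11 and 13 are taken as commercial.

## Route

Step 1
Reactants: 1 phloroglucinol
Product: 2 3,5-dihydroxyphenyl N,N-diethylcarbamate
Conditions: 1 (3 equiv), Et2NCOCl (1 equiv), K2CO3, MeCN, reflux; excess 1 washed out with water
Reagents that add atoms: diethylcarbamoyl chloride CCN(CC)C(=O)Cl
Why: O-carbamoylation of a phenol, where the excess of cheap, water-soluble 1 and the deactivating effect of the first carbamate should hold the reaction at the mono stage.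

Step 2
Reactants: 2 3,5-dihydroxyphenyl N,N-diethylcarbamate
Product: 3 3,5-bis(methoxymethoxy)phenyl N,N-diethylcarbamate
Conditions: MOMCl (2.5 equiv), i-Pr2NEt, CH2Cl2, 0 °C to rt
Reagents that add atoms: chloromethyl methyl ether COCCl
Why: Standard O-alkylation of phenols to MOM acetals, which tolerate alkyllithiums, hydride and fluoride and also assist the metalations that follow.

Step 3
Reactants: 3 3,5-bis(methoxymethoxy)phenyl N,N-diethylcarbamate
Product: 5 3,5-bis(methoxymethoxy)-2-(trimethylsilyl)phenyl N,N-diethylcarbamate, via aryllithium 4 (not isolated)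
Conditions: s-BuLi, TMEDA, THF, −78 °C; TMSCl, −78 °C to rt
Reagents that add atoms: chlorotrimethylsilane C[Si](C)(C)Cl
Why: Directed ortho metalation, in which the carbamate (the strongest oxygen-based directing group) and the adjacent OMOM cooperate, so one of the two equivalent flanked C–H sites should be lithiated in preference to the C–H between the two MOM ethers, followed by a silyl quench.

Step 4
Reactants: 5 3,5-bis(methoxymethoxy)-2-(trimethylsilyl)phenyl N,N-diethylcarbamate; 6 geranyl bromide
Product: 8 2-[(2E)-3,7-dimethylocta-2,6-dienyl]-3,5-bis(methoxymethoxy)-6-(trimethylsilyl)phenyl N,N-diethylcarbamate, via aryllithium 7 (not isolated)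
Conditions: s-BuLi, TMEDA, THF, −78 °C; CuBr·SMe2 (10 mol %), 6, −78 to −40 °C
Reagents that add atoms: none
Why: Second directed ortho metalation at the remaining carbamate-flanked site (silicon blocks the first), then copper-catalysed SN2 allylation that keeps the E geometry; silicon is installed before geranyl to avoid lateral lithiation, and the low temperature suppresses the anionic ortho-Fries shift.

Step 5
Reactants: 8 geranyl silyl carbamate
Product: 9 2-[(2E)-3,7-dimethylocta-2,6-dienyl]-3,5-bis(methoxymethoxy)-6-(trimethylsilyl)phenol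
Conditions: LiAlH4, THF, reflux; Rochelle salt work-up
Reagents that add atoms: none
Why: Hydride reduction of an aryl carbamate releases the phenoxide with a small nucleophile that reaches the hindered carbonyl; alkenes, MOM ethers and the aryl silane are inert, and the neutral work-up avoids protodesilylation.

Step 6
Reactants: 9 geranyl silyl phenol
Product: 10 2-[(2E)-3,7-dimethylocta-2,6-dienyl]-3,5-bis(methoxymethoxy)-6-(trimethylsilyl)phenyl trifluoromethanesulfonate
Conditions: Tf2O, pyridine, CH2Cl2, −20 to 0 °C
Reagents that add atoms: triflic anhydride O=S(=O)(OS(=O)(=O)C(F)(F)F)C(F)(F)F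
Why: O-triflation of an o-silylphenol gives the o-silylaryl triflate (Kobayashi-type aryne precursor), with excess pyridine keeping the medium free of acid.

Step 7
Reactants: 11 methyl 4-hydroxybenzoate
Product: 12 methyl 4-(methoxymethoxy)benzoate
Conditions: MOMCl, i-Pr2NEt, CH2Cl2, 0 °C to rt
Reagents that add atoms: chloromethyl methyl ether COCCl
Why: Standard MOM protection, using the same group as on ring A so that one final step unmasks all three phenols.

Step 8
Reactants: 12 methyl 4-(methoxymethoxy)benzoate; 13 N,N-dimethylacetamide
Product: 15 3-[4-(methoxymethoxy)phenyl]-N,N-dimethyl-3-oxopropanamide, via lithium enolate 14 (not isolated)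
Conditions: LDA (2.2 equiv), 13 (2.2 equiv), THF, −78 °C; 12, −78 to 0 °C; aq NH4Cl
Reagents that add atoms: none
Why: Crossed Claisen condensation of an amide enolate with a non-enolisable ester forms C2–C3, the second equivalent of base driving it by deprotonating the β-keto amide.

Step 9
Reactants: 15 β-keto amide
Product: 16 (3S)-3-hydroxy-3-[4-(methoxymethoxy)phenyl]-N,N-dimethylpropanamide
Conditions: RuCl[(S,S)-TsDPEN](p-cymene) (1 mol %), HCO2H/Et3N 5:2, CH2Cl2, rt
Reagents that add atoms: none
Why: Noyori–Ikariya asymmetric transfer hydrogenation, a reaction type established for aryl β-keto amides; the (S,S) catalyst should deliver hydride to the face that gives the (S) benzylic alcohol (aryl ranks above CH2, as in 1-phenylethanol), and the buffered medium should spare the MOM ether.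

Step 10
Reactants: 10 o-silylaryl triflate; 16 (S)-β-hydroxy amide (1.5 equiv)
Product: 21 (2S)-8-geranyl-5,7,4'-tris(methoxymethoxy)flavanone, via potassium alkoxide 17 (not isolated), via aryne 18 (not isolated), via aryl anion 19 (not isolated), via hemiaminal alkoxide 20 (not isolated)
Conditions: 16, KH, THF, 0 °C; anhydrous KF, 18-crown-6; slow addition of 10, 0 °C to rt; AcOH/THF, −40 °C, then pH 5 buffer
Reagents that add atoms: none
Why: Proposed new method: fluoride removes the C4a silyl group of 10 and triflate leaves C8a to give aryne 18, the preformed proton-free alkoxide 17 adds through oxygen to C8a, and the C4a carbanion 19 attacks the amide carbonyl C4 to close ring C as hemiaminal alkoxide 20, which gives ketone 21 and Me2NH only on the cold acidic quench. The closest known reaction types are the aryne annulations of salicylate esters to xanthones and of β-lactams to 2,3-dihydroquinolin-4-ones (heteroatom addition, then acyl capture of the aryl anion) and the Parham cyclisation of o-lithioaryl ethers onto tethered amides, the new element being an aliphatic β-hydroxy amide alkoxide as the partner. Ring C closes 6-exo-trig (C4a onto C4=O) directly after the intermolecular O1–C8a bond. No lasting stereocentre is created, and C2 should pass unchanged from 16 because none of its bonds is touched, a dialkylamide aldolate is the acyl derivative least prone to retro-aldol cleavage, and C4 stays sp3 with a very poor leaving group (no enolisable ketone, hence no retro-oxa-Michael opening) as long as base is present. The step needs oxygen attack at C8a and not at C4a, which the C5 OMOM group next to C4a should secure by polarising and distorting the aryne so that charge builds at C4a, an effect expected to outweigh the steric bias of the C8 geranyl CH2 and the weak opposing pull of the C7 oxygen. It also needs acyl capture to outrun protonation or α-deprotonation, which the absence of any O–H or N–H acid (KH, H2 escapes), the low acidity of amide α-protons and the six-membered transition state should secure.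

Step 11
Reactants: 21 (2S)-8-geranyl-5,7,4'-tris(methoxymethoxy)flavanone
Product: 22 sophoraflavanone A [(2S)-8-geranylnaringenin]
Conditions: HCl (about 1 M, from conc. aq HCl), MeOH, 40 °C, stopped at full conversion
Reagents that add atoms: none
Why: Acid-catalysed acetal solvolysis of phenolic MOM ethers, a reaction type in routine use on prenylated and geranylated flavanones; C2 is labile mainly to base, so short exposure to mild acid should preserve both the configuration and the geranyl chain.

## Compound list

1 | phloroglucinol | Oc1cc(O)cc(O)c1 | starting material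
2 | 3,5-dihydroxyphenyl N,N-diethylcarbamate | CCN(CC)C(=O)Oc1cc(O)cc(O)c1 | intermediate
3 | 3,5-bis(methoxymethoxy)phenyl N,N-diethylcarbamate | CCN(CC)C(=O)Oc1cc(OCOC)cc(OCOC)c1 | intermediate
4 | 2-lithio derivative of 3 | CCN(CC)C(=O)Oc1cc(OCOC)cc(OCOC)c1[Li] | intermediate
5 | 3,5-bis(methoxymethoxy)-2-(trimethylsilyl)phenyl N,N-diethylcarbamate | CCN(CC)C(=O)Oc1cc(OCOC)cc(OCOC)c1[Si](C)(C)C | intermediate
6 | geranyl bromide, (2E)-1-bromo-3,7-dimethylocta-2,6-diene | CC(C)=CCC/C(C)=C/CBr | starting material
7 | 6-lithio derivative of 5 | CCN(CC)C(=O)Oc1c([Li])c(OCOC)cc(OCOC)c1[Si](C)(C)C | intermediate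
8 | 2-geranyl-3,5-bis(methoxymethoxy)-6-(trimethylsilyl)phenyl N,N-diethylcarbamate | CC(C)=CCC/C(C)=C/Cc1c(OCOC)cc(OCOC)c([Si](C)(C)C)c1OC(=O)N(CC)CC | intermediate
9 | 2-geranyl-3,5-bis(methoxymethoxy)-6-(trimethylsilyl)phenol | CC(C)=CCC/C(C)=C/Cc1c(OCOC)cc(OCOC)c([Si](C)(C)C)c1O | intermediate
10 | 2-geranyl-3,5-bis(methoxymethoxy)-6-(trimethylsilyl)phenyl triflate | CC(C)=CCC/C(C)=C/Cc1c(OCOC)cc(OCOC)c([Si](C)(C)C)c1OS(=O)(=O)C(F)(F)F | intermediate
11 | methyl 4-hydroxybenzoate | COC(=O)c1ccc(O)cc1 | starting material
12 | methyl 4-(methoxymethoxy)benzoate | COCOc1ccc(C(=O)OC)cc1 | intermediate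
13 | N,N-dimethylacetamide | CC(=O)N(C)C | starting material
14 | lithium enolate of 13 | C=C(O[Li])N(C)C | intermediate
15 | 3-[4-(methoxymethoxy)phenyl]-N,N-dimethyl-3-oxopropanamide | COCOc1ccc(C(=O)CC(=O)N(C)C)cc1 | intermediate
16 | (3S)-3-hydroxy-3-[4-(methoxymethoxy)phenyl]-N,N-dimethylpropanamide | O[C@H](c1ccc(OCOC)cc1)CC(=O)N(C)C | intermediate
17 | potassium alkoxide of 16 | [K+].[O-][C@H](c1ccc(OCOC)cc1)CC(=O)N(C)C | intermediate
18 | 6-geranyl-3,5-bis(methoxymethoxy)benzyne (C4a≡C8a) | CC(C)=CCC/C(C)=C/CC1=C(OCOC)C=C(OCOC)C#C1 | intermediate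
19 | C4a aryl anion (potassium salt) of the (S)-aryl ether amide | CC(C)=CCC/C(C)=C/Cc1c(OCOC)cc(OCOC)[c-]c1O[C@H](c1ccc(OCOC)cc1)CC(=O)N(C)C.[K+] | intermediate
20 | potassium (2S)-4-(dimethylamino)-8-geranyl-5,7,4'-tris(methoxymethoxy)flavan-4-olate | CC(C)=CCC/C(C)=C/Cc1c(OCOC)cc(OCOC)c2c1O[C@H](c1ccc(OCOC)cc1)CC2([O-])N(C)C.[K+] | intermediate
21 | (2S)-8-geranyl-5,7,4'-tris(methoxymethoxy)flavanone | CC(C)=CCC/C(C)=C/Cc1c(OCOC)cc(OCOC)c2c1O[C@H](c1ccc(OCOC)cc1)CC2=O | intermediate
22 | sophoraflavanone A | CC(C)=CCC/C(C)=C/Cc1c(O)cc(O)c2c1O[C@H](c1ccc(O)cc1)CC2=O | target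

## Step count and risks

Total step count: 11. Longest linear sequence: 8 (steps 1–6, 10, 11).

**1. Step 10.**
- *What may go wrong:* capture of the aryne by the secondary alkoxide may be too slow against other aryne consumption; the alkoxide may attack the sulfur of the triflate; the aryl anion may be protonated before acyl capture; regioselectivity may erode next to the geranyl group.
- *Fallback, from 10 back to 21:*
  - (E)-4-(methoxymethoxy)cinnamic acid F1 is made by Doebner condensation of commercial 4-(methoxymethoxy)benzaldehyde with malonic acid.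
  - F1 is heated with 10 and CsF in THF. The known insertion of arynes into the C–O bond of carboxylic acids (O-arylation at C8a, then O-to-C acyl shift onto C4a) should give 3'-geranyl-2'-hydroxy-4,4',6'-tris(methoxymethoxy)chalcone F2.
  - NaOAc in EtOH closes F2 by oxa-Michael addition to the racemic flavanone F3.
  - Kinetic resolution by transfer hydrogenation with RuCl[(R,R)-TsDPEN](p-cymene), HCO2H/Et3N should reduce the (2R) enantiomer to the cis-(2R,4R)-flavan-4-ol F4. The unreduced (2S) ketone is 21 and is separated by chromatography.

**2. Step 3.**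
- *What may go wrong:* lithiation between the two MOM ethers may compete with lithiation at the carbamate-flanked site.
- *Fallback, from 1 back to 5, replacing C–H metalation by halogen-based placement of silicon:*
  - 1 is converted with two equivalents of MOMCl into 3,5-bis(methoxymethoxy)phenol F5.
  - Amine-catalysed ortho-bromination (NBS, cat. i-Pr2NH, CH2Cl2) gives 2-bromo-3,5-bis(methoxymethoxy)phenol F6.
  - HMDS gives its trimethylsilyl ether F7.
  - n-BuLi at −78 °C triggers bromine–lithium exchange and retro-Brook O-to-C silyl shift to 3,5-bis(methoxymethoxy)-2-(trimethylsilyl)phenol F8.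
  - NaH/Et2NCOCl converts F8 into 5.

**3. Step 11.**
- *What may go wrong:* acid-induced addition of the freed 7-OH to the proximal geranyl alkene (chroman formation), or acid-induced opening of ring C with loss of configuration.
- *Fallback, from 21 back to 22, replacing Brønsted-acid solvolysis by trans-protection:*
  - TESOTf and 2,2'-bipyridyl in CH2Cl2 at 0 °C exchange the aromatic MOM ethers for silyl ethers, giving (2S)-8-geranyl-5,7,4'-tris(triethylsilyloxy)flavanone F9.
  - Et3N·3HF in THF at 0 °C, under buffered and nearly neutral conditions, then releases 22.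

## Further compounds

F1 | step 10 | (E)-4-(methoxymethoxy)cinnamic acid | COCOc1ccc(/C=C/C(=O)O)cc1
F2 | step 10 | 3'-geranyl-2'-hydroxy-4,4',6'-tris(methoxymethoxy)chalcone | CC(C)=CCC/C(C)=C/Cc1c(OCOC)cc(OCOC)c(C(=O)/C=C/c2ccc(OCOC)cc2)c1O
F3 | step 10 | racemic 8-geranyl-5,7,4'-tris(methoxymethoxy)flavanone | CC(C)=CCC/C(C)=C/Cc1c(OCOC)cc(OCOC)c2c1OC(c1ccc(OCOC)cc1)CC2=O
F4 | step 10 | (2R,4R)-8-geranyl-5,7,4'-tris(methoxymethoxy)flavan-4-ol | CC(C)=CCC/C(C)=C/Cc1c(OCOC)cc(OCOC)c2c1O[C@@H](c1ccc(OCOC)cc1)C[C@H]2O
F5 | step 3 | 3,5-bis(methoxymethoxy)phenol | COCOc1cc(O)cc(OCOC)c1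
F6 | step 3 | 2-bromo-3,5-bis(methoxymethoxy)phenol | COCOc1cc(O)c(Br)c(OCOC)c1
F7 | step 3 | [2-bromo-3,5-bis(methoxymethoxy)phenoxy]trimethylsilane | COCOc1cc(O[Si](C)(C)C)c(Br)c(OCOC)c1
F8 | step 3 | 3,5-bis(methoxymethoxy)-2-(trimethylsilyl)phenol | COCOc1cc(O)c([Si](C)(C)C)c(OCOC)c1
F9 | step 11 | (2S)-8-geranyl-5,7,4'-tris(triethylsilyloxy)flavanone | CC(C)=CCC/C(C)=C/Cc1c(O[Si](CC)(CC)CC)cc(O[Si](CC)(CC)CC)c2c1O[C@H](c1ccc(O[Si](CC)(CC)CC)cc1)CC2=O
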